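The readings are simulated with constants of no real substance, noise included.

Over 3.0 min the flasks below differ in one thing: when the reagent or the starting material goes in.

| flask | starting material | reagent | free catalyst | remark | time |
|---|---|---|---|---|---|
| amber | 0.10 M | 0.050 M | 1 mM | run made earlier |  |
| red | 0.10 M | 0.075 M | 1 mM | run made earlier |  |
| zeta | 0.10 M | 0.0500 M (fed, over 10 s) | 1.0 mM | all else is in the flask from the start; the feed brings no volume worth counting | 3.0 min |
| delta | 0.10 M | 0.0500 M | 1.0 mM | everything together at the start | 3.0 min |
| alpha | 0.10 M (fed, over 40 s) | 0.0500 M | 1.0 mM | all else is in the flask from the start; the feed brings no volume worth counting | 3.0 min |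
| theta | 0.10 M | 0.0500 M (fed, over 40 s) | 1.0 mM | all else is in the flask from the start; the feed brings no volume worth counting | 3.0 min |

| amber: time / min | amber: product / % | red: time / s | red: product / % |
|---|---|---|---|
| 0.250 | 0.4 | 10.0 | 0.5 |
| 0.833 | 2.6 | 15.0 | 0.6 |
| 1.33 | 4.6 | 20.0 | 0.7 |
| 2.00 | 6.8 | 30.0 | 2.1 |
| 3.00 | 10.4 | 40.0 | 2.5 |

(each reading ± 0.3 percentage points)

- steps that have been proposed: catalyst intermediate B <-> catalyst intermediate C; catalyst intermediate C -> free catalyst + product; starting material + catalyst intermediate A <-> catalyst intermediate B; reagent + free catalyst -> catalyst intermediate A

* the best flask by amount of product, in percent of the starting material charged; "all alike" if 1.5 percentage points covers them all (zeta / delta / alpha / theta / all alike)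
* amount of product at the end, in percent of the starting material charged, zeta
* amount of product at the end, in percent of the starting material charged, delta
* amount of product at the end, in percent of the starting material charged, alpha
* amount of product at the end, in percent of the starting material charged, theta

In the proposed steps, reagent and free catalyst form catalyst intermediate A, which takes up starting material to give catalyst intermediate B. That turns into catalyst intermediate C, which releases product and free catalyst.

First question: which concentration does the rate follow? Between 0.833 min and 3.00 min the amber run gives 3.60 min⁻¹ as its turnover frequency, the product made per catalyst charged per unit time. The red run, between 10.0 s and 40.0 s, reads 4.00 min⁻¹, a rough reading with a scatter of 0.3 percentage points on a rise of 2 points. So 1.50 times the reagent brings 1.11 times the turnover frequency, an apparent order in [reagent] of about 0.260. You therefore tie the rate to [free catalyst] as charged, though that is your assumption, since neither earlier run varies it.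

Second question: what does a feed cost? Take the rate during a reagent feed as growing with the fed fraction raised to that order; its mean over the feed is then 0.794 of the full rate, so you charge each feed 0.206 of its duration as lost time. Turnover frequency times catalyst over starting material makes that 0.12 points for the quick feed and 0.5 points for the slow one. No run tests a starting-material feed, so alpha takes the same charge as theta.

Delta repeats amber, so you expect 10.4% there and 9.90% for alpha and theta. The widest gap, 0.5 points, is smaller than the margin of 1.5 points, so the flasks count as equal.

The forecast, holding that “Reagent mainly sets the start-up”, says all alike with 10.1%, 10.4%, 9.9% and 9.6% for zeta, delta, alpha and theta, lower than your 9.90% for theta.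

The flasks give 9.81%, 10.0%, 9.48% and 9.30% in that order, a spread of 0.70 points, so the outcome is all alike.

    catalyst intermediate B ⇌ catalyst intermediate C (K = 0.120, k = 1.30 s⁻¹)
    catalyst intermediate C → free catalyst + product (k = 1.20 s⁻¹)
    starting material + catalyst intermediate A ⇌ catalyst intermediate B (K = 18.0 L mol⁻¹, k = 15.0 L mol⁻¹ s⁻¹)
    reagent + free catalyst → catalyst intermediate A (k = 5.90 L mol⁻¹ s⁻¹)

Now take a flask like delta with 6.0 × 10⁻⁴ M of free catalyst. Turnover frequency, times catalyst over starting material, times 3.0 min, gives 10.8% for delta, which gave 10.0%, and 6.48% for this neighbour. The neighbour gives 6.13% of product, with 93.6% of its starting material remaining.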